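Late in the midnight run, at 120 s, the left-handed substrate stood at 1.40% of its own charge and the right-handed substrate at 10.0%, so I stopped counting what was made and reckoned with the fraction left of each hand.

all flasks: left-handed substrate 13 mM; right-handed substrate 13 mM; racemization catalyst 66 µM

| run | reagent | remark | time |
|---|---|---|---|
| noon | 34 mM (fed, over 12 s) | run made earlier |  |
| midnight | 140 mM (fed, over 12 s) | run made earlier |  |
| Wednesday's | 26.0 mM (fed, over 12 s) |  | 4.0 min |
| Monday's | 100 mM (fed, over 12 s) |  | 4.0 min |

- noon (time / s: right-handed substrate / %, left-handed substrate / %, left-handed product / %): 10.0: 49.0, 47.1, 2.6; 20.0: 46.1, 42.1, 8.1; 30.0: 44.0, 37.7, 12.2; 50.0: 40.4, 30.0, 18.8; 80.0: 35.1, 23.1, 24.3; 90.0: 32.9, 21.8, 26.1; 120: 29.1, 18.3, 29.4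
- midnight (time / s: right-handed substrate / %, left-handed substrate / %, left-handed product / %): 15.0: 41.6, 31.3, 18.8; 30.0: 29.4, 14.8, 34.4; 50.0: 19.9, 6.5, 42.2; 60.0: 16.0, 3.6, 43.3; 80.0: 10.4, 1.3, 45.6; 90.0: 8.9, 1.5, 45.6; 120: 5.0, 0.7, 47.1

(scatter of a reading: 0.3 percentage points)

- reagent is single-handed; left-handed substrate and right-handed substrate are mirror images of each other, charged as a racemate, each of them at the stated concentration
- on the list of suspects stand: reagent + racemization catalyst -> spent catalyst; left-handed product <-> right-handed product; left-handed substrate + racemization catalyst <-> right-handed substrate + racemization catalyst; reagent + left-handed substrate -> left-handed product; reagent + right-handed substrate -> right-handed product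
- an excess is the difference of the two amounts in percent of their sum
- an excess is below zero if the other one leads
- the handed part of reagent does not stay in what it makes, so the products of the two hands are mirror images too

* the winner by excess of right-handed substrate over left-handed substrate among what is left of the two; "neither" if no more than 2 percentage points parts them (Wednesday's / Monday's / neither)
* excess of right-handed substrate over left-handed substrate among what is left of the two at the end, Wednesday's
* excess of right-handed substrate over left-handed substrate among what is left of the two at the end, Monday's

At 120 s the noon run gave 1.86, and this exponent, the logarithm of the left-handed fraction left divided by that of the right-handed fraction left, is an apparent selectivity factor. The midnight run read 1.85 at the same time. Monday's flask, like the midnight run, holds reagent above the substrate, so I took each hand as pseudo-first-order, its logarithm growing with reagent level times time. Monday's then gets 1.33 times the midnight dose, and my reckoning gave an excess of 86.5%. But the left-to-right ratio seemed to level off at the end of the midnight run. Held at its last reading, that ratio gives an excess of 75.4%, lower than my figure, yet the last left-handed reading of 0.7% carries a scatter of 0.3 percentage points, so I did not trust that ratio, and I kept my figure.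

Wednesday's was harder. Its reagent equals the two hands together, so I set the reagent fraction left equal to the mean substrate fraction left. The noon run's mean fraction of 47.4% gave a mean constant of 0.254 /M/s, hence a fraction left of 0.393. With the exponent unchanged, that meant 28.3%. The objection stood, though: in the noon run the exponent had fallen from 2.21 at 30.0 s to 1.86, and Wednesday's runs about twice as long. So I expected less than that figure from Wednesday's.

The forecast named Monday's, with 19% for Wednesday's and 68% for Monday's, holding that “catalyst death looks slow at most”.

The flasks gave Monday's: 21.8% for Wednesday's and 85.4% for Monday's.

    reagent + racemization catalyst → spent catalyst (k = 0.0640 /M/s)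
    left-handed product ⇌ right-handed product (k = 0.00850 /s)
    left-handed substrate + racemization catalyst ⇌ right-handed substrate + racemization catalyst, rate k3*[racemization catalyst]*[left-handed substrate] forward; the back reaction follows from the equilibrium constant (k = 48.0 /M/s)
    reagent + left-handed substrate → left-handed product (k = 0.400 /M/s)
    reagent + right-handed substrate → right-handed product (k = 0.160 /M/s)

At the end Monday's exponent read 1.78 and Wednesday's 1.59, while racemization catalyst stood at 30.5% in Monday's and 79.3% in Wednesday's. Neither flask was at rest: at 40.0 min Monday's excess reaches >99.9% and Wednesday's sinks to 6.24%. For the flask like Wednesday's but with 10 mM of reagent, the same constant gives a mean fraction left of 0.723, and Wednesday's exponent, read at the same time, gives 6.94%. That flask gives 6.78%.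

The readings are calculated on assumed constants, noise included.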